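**Plan**
1. Numbering follows the labdanes (ring A = C1–C5 and C10; ring B = C5–C10; chain C11–C16); β is the side of the C10 methyl, α the other side; the target is (1S,2S,4aS,6R,8aR) in decalin locants.
2. Retrosynthetic cuts, in order: C13=C14 (phosphonate olefination of a C13 methyl ketone), C11–C12 (alkylborane plus bromoacetone), C9=C11 (methylenation of a C9 ketone), C3–Br (from a C3 ketone), C8–O (brought over from C6 by epoxide transposition), one C4–CH3, and last C1–C10 together with C4–C5 of ring A ([4+2]).
3. Enabling feature: the fusion carbons C10 (methyl) and C5 lie between C9 and C6 and C8 carries a methyl, so ring B is one methyl-bearing alkene of 2,6-dimethylbenzoquinone with both carbonyl carbons, while C1–C4 with the heteroatom on C3 is a 2-silyloxydiene.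
4. Forward: ring B comes from a phenol, ring A is closed onto it by the cycloaddition, C4 is methylated, the fusion is turned trans, the C6 oxygen is shifted to C8, bromide is set at C3, and the chain is grown from the C9 ketone (C11, then C12/C13/C16, then C14/C15).
5. Stereochemistry: C10 from the chiral Lewis acid; C5 by equilibration next to the C6 ketone; C8 from α-face epoxidation; C3 by equatorial hydride delivery then SN2 inversion; C9 by α-face hydroboration; the E alkene from the olefination.

Key step: step 3

Assumption: the (S)-configured oxazaborolidinium ion is taken to give adduct 5 with the 8aR (C10) configuration; should the sense of induction be the opposite, the (R)-catalyst is used and nothing else changes.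

Step 1
Reactants: 1 4-methoxy-2,6-dimethylphenol
Product: 2 4,4-dimethoxy-2,6-dimethylcyclohexa-2,5-dien-1-one
Conditions: PhI(OAc)2 (1.1 equiv), MeOH, 0 °C
Reagents that add atoms: methanol, CO
Why: Oxidative dearomatisation of a para-methoxyphenol by the hypervalent iodine reagent gives a phenoxenium-type intermediate that methanol traps at the methoxy-bearing carbon, a standard route to quinone monoketals that creates no stereocentre and leaves one carbonyl as the only Lewis-basic activating site.

Step 2
Reactants: 3 pent-1-en-3-one (ethyl vinyl ketone)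
Product: 4 (Z)-tert-butyldimethyl(penta-1,3-dien-3-yloxy)silane
Conditions: TBSOTf (1.1 equiv), Et3N (1.3 equiv), Et2O, −78 → 0 °C
Reagents that add atoms: tert-butyldimethylsilyl trifluoromethanesulfonate, CC(C)(C)[Si](C)(C)OS(=O)(=O)C(F)(F)F
Why: Soft enolisation and O-silylation of an ethyl ketone with a silyl triflate and a tertiary amine, which is expected to give mainly the (Z)-silyl enol ether, i.e. the diene whose methyl group points outwards in the s-cis conformation needed for cycloaddition.

Step 3
Reactants: 2 quinone monoketal; 4 (Z)-silyloxydiene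
Product: 5 cis-fused adduct (4aS,5R,8aR)-6-(tert-butyldimethylsilyloxy)-4,4-dimethoxy-2,5,8a-trimethyl-4a,5,8,8a-tetrahydronaphthalen-1(4H)-one
Conditions: (S)-3,3-diphenyl-1-(o-tolyl)tetrahydro-1H,3H-pyrrolo[1,2-c][1,3,2]oxazaborole (20 mol%) + HNTf2 (18 mol%), 4 (3 equiv), CH2Cl2, −78 → −20 °C; Et3N quench
Reagents that add atoms: none
Why: The cationic boron Lewis acid binds the only carbonyl of 2 (C9=O) and lowers the LUMO of the enone, so that the electron-rich diene 4 adds across C5=C10 in a concerted but asynchronous [4+2] cycloaddition in which the C4–C5 bond (enol-ether terminus to enone β-carbon) runs ahead of the C1–C10 bond. The closest known reaction type is the oxazaborolidinium-catalysed enantioselective Diels–Alder reaction of quinones and quinone monoketals with 2-silyloxy-1,3-dienes. Ring A is closed as a six-membered carbocycle by intermolecular suprafacial [4+2] cycloaddition, both new σ-bonds being made in this one step. C10 and C5 come out cis because the ring alkene adds suprafacially, the C4 methyl ends up α (trans to the C10 methyl) because the diene is Z and the C9 carbonyl lies endo, and the absolute configuration at C10 is set by the chiral catalyst, which must choose one of the two enantiotopic alkene faces. Regiochemistry is secured by the substrate: C6 is masked as a ketal, so activation can only come from C9 and the nucleophilic diene terminus C4 must bond to C5, and the 2,6-dimethyl pattern makes both alkenes constitutionally identical. The step is expected to be slow (a quaternary C10 is formed and C5 is next to the ketal carbon), which is why the diene is used in excess and as its tert-butyldimethylsilyl ether.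

Step 4
Reactants: 5 cis-fused adduct
Product: 6 cis-fused ring-A enone (6,6-dimethoxy-4α,8,10β-trimethyl-1,7-diene-3,9-dione; 5β-H)
Conditions: Pd(OAc)2 (1.1 equiv), MeCN, 23 °C
Reagents that add atoms: none
Why: Saegusa–Ito oxidation, in which the silyl enol ether gives an enolate of divalent palladium bound at C2 and β-hydride elimination from C1 releases zerovalent palladium and the C1=C2 enone regiospecifically, because the enol ether delivered by the cycloaddition is C2=C3; the stereocentres at C4, C5 and C10 are not touched.

Step 5
Reactants: 6 cis-fused ring-A enone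
Product: 8 cis-fused 4,4-dimethyl enone ketal (6,6-dimethoxy-4,4,8,10β-tetramethyl-1,7-diene-3,9-dione; 5β-H), via lithium C3–C4 dienolate 7 (not isolated)
Conditions: LiN(i-Pr)2 (1.2 equiv), THF, −78 °C; MeI (5 equiv), −78 → 0 °C
Reagents that add atoms: iodomethane, CI
Why: Kinetic α′-deprotonation and alkylation of a cyclohexenone, where C4–H is the only enolisable position of 6 (C10 is quaternary and the C9 enone has neither α′- nor γ-hydrogen), so the cross-conjugated lithium dienolate is methylated at C4, which becomes the gem-dimethyl carbon and is no longer a stereocentre.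

Step 6
Reactants: 8 cis-fused 4,4-dimethyl enone ketal
Product: 10 trans-fused trione (4,4,8,10β-tetramethyl-1,7-diene-3,6,9-trione; 5α-H), via cis-fused trione 9 (not isolated)
Conditions: 2 M aq. HCl, THF, 23 → 45 °C
Reagents that add atoms: water, O
Why: Acid-catalysed ketal hydrolysis followed by enolisation of the new C6 ketone towards C5 (thermodynamic epimerisation), with C5 set by equilibration to the trans-fused isomer (5α-H), which is expected both from the stability pattern of 4,4,10-trimethyl-6-oxodecalins and from protonation of the C5 enol on the face away from the C10 methyl, while the quaternary C10 cannot change.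

Step 7
Reactants: 10 trans-fused trione
Product: 11 7α,8α-epoxy trione (8β-methyl)
Conditions: 30% aq. H2O2 (1.5 equiv), Na2CO3 (0.3 equiv), THF–H2O, 0 °C
Reagents that add atoms: hydrogen peroxide, OO
Why: Weitz–Scheffer nucleophilic epoxidation, in which hydroperoxide adds to the doubly activated C7=C8 bond of the ene-dione much faster than to the hindered ring-A enone and approaches from the α-face, away from the axial methyl groups on C10 and C4, so that the epoxide oxygen (the future C8 hydroxyl) is α and the C8 methyl β.

Step 8
Reactants: 11 7α,8α-epoxy trione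
Product: 13 8α-hydroxy-4,4,8β,10β-tetramethyl-1,6-diene-3,9-dione (trans-fused), via C6 hydrazone 12 (not isolated)
Conditions: N2H4·H2O (2 equiv), AcOH (0.2 equiv), MeOH, 0 → 23 °C
Reagents that add atoms: none
Why: Wharton transposition, in which hydrazine condenses with the C6 ketone (C9 lies between two fully substituted carbons and the ring-A enone is hindered and less electrophilic), the hydrazone opens the epoxide at C7 and loses nitrogen to give the C6=C7 alkene and the C8 alkoxide, so that C8 keeps the epoxide configuration (8α-OH), the C6 oxygen is removed and C5 becomes a non-epimerisable allylic centre.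

Step 9
Reactants: 13 8α-hydroxy-1,6-diene-3,9-dione
Product: 14 8α-hydroxy-4,4,8β,10β-tetramethyl-trans-decalin-3,9-dione
Conditions: H2 (3 atm), RhCl(PPh3)3 (10 mol%), toluene–EtOH, 40 °C
Reagents that add atoms: none
Why: Homogeneous catalytic hydrogenation of the two 1,2-disubstituted alkenes (conjugated C1=C2 and isolated C6=C7) with RhCl(PPh3)3, chosen because it should cause neither double-bond migration towards C5 nor hydrogenolysis of the allylic tertiary alcohol nor ketone reduction; no stereocentre is created since all four carbons become methylene groups.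

Step 10
Reactants: 14 8α-hydroxy-3,9-dione
Product: 15 3α,8α-dihydroxy-4,4,8β,10β-tetramethyl-trans-decalin-9-one
Conditions: LiBH(s-Bu)3 (L-Selectride, 2.5 equiv), THF, −78 °C; then H2O
Reagents that add atoms: none
Why: Bulky-hydride reduction of a cyclohexanone, in which the trialkylborohydride attacks the C3 carbonyl along the equatorial trajectory (β-side) to give the axial 3α-alcohol, whereas the C9 ketone between two fully substituted carbons should be inert at this temperature.

Step 11
Reactants: 15 3α,8α-dihydroxy-9-one
Product: 16 3β-bromo-8α-hydroxy-4,4,8β,10β-tetramethyl-trans-decalin-9-one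
Conditions: PPh3 (3 equiv), CBr4 (3 equiv), pyridine (1 equiv), toluene, 23 → 60 °C
Reagents that add atoms: carbon tetrabromide, BrC(Br)(Br)Br
Why: Appel bromination, in which the alkoxyphosphonium salt of the axial secondary alcohol is displaced by bromide from the β-side with inversion (SN2) to give the equatorial 3β-bromide, the hindered tertiary hydroxyl at C8 not being activated.

Step 12
Reactants: 16 3β-bromo-8α-hydroxy-9-one
Product: 18 3β-bromo-4,4,8β,10β-tetramethyl-9-methylene-trans-decalin-8α-ol, via β-hydroxysilane 17 (not isolated)
Conditions: Me3SiCH2Li (4 equiv), THF, −78 → 23 °C; aq. NH4Cl; crude product, KH (4 equiv), THF, 0 → 50 °C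
Reagents that add atoms: (trimethylsilyl)methyllithium, [Li]C[Si](C)(C)C
Why: Peterson olefination, in which the silyl-stabilised alkyllithium (no β-hydrogen, so no reduction) adds to the non-enolisable C9 ketone and the potassium alkoxide of the β-hydroxysilane expels trimethylsilanolate to give the exocyclic C9=C11 alkene, the only alkene that can form, so the C9 configuration of 17 is of no consequence.

Step 13
Reactants: 18 9-methylene-8α-ol
Product: 20 4-[(1S,2S,4aS,6R,8aR)-6-bromo-2-hydroxy-2,5,5,8a-tetramethyldecahydronaphthalen-1-yl]butan-2-one, via C11 alkylborane 19 (not isolated)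
Conditions: 9-borabicyclo[3.3.1]nonane (9-BBN-H, 3 equiv), THF, 65 °C; then bromoacetone (2 equiv), potassium 2,6-di-tert-butylphenoxide (2 equiv), THF, 0 → 23 °C
Reagents that add atoms: bromoacetone, CC(=O)CBr
Why: Hydroboration followed by base-mediated α-alkylation of an α-bromo ketone by the B-alkyl-9-borabicyclononane (borate 1,2-shift), in which boron adds to C11 and hydrogen to C9 from the α-face because the β-face is blocked by the axial methyls on C8 and C10 (this sets 9α-H), and the deprotonated bromoacetone then adds to boron, the primary alkyl group migrates to carbon with loss of bromide and the boron enolate is protonated by the phenol, leaving the C11–C12 bond and the C13 ketone.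

Step 14
Reactants: 20 methyl ketone
Product: 21 ethyl (2E)-5-[(1S,2S,4aS,6R,8aR)-6-bromo-2-hydroxy-2,5,5,8a-tetramethyldecahydronaphthalen-1-yl]-3-methylpent-2-enoate
Conditions: (EtO)2P(O)CH2CO2Et (4 equiv), NaH (3.5 equiv), THF, 0 → 50 °C
Reagents that add atoms: triethyl phosphonoacetate, CCOC(=O)CP(=O)(OCC)OCC
Why: Horner–Wadsworth–Emmons olefination of a methyl ketone with a stabilised phosphonate anion, which should give mainly the (E)-trisubstituted enoate (C12 chain trans to the ester), the minor (Z)-isomer to be removed by chromatography.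

Step 15
Reactants: 21 (E)-enoate
Product: 22 (1S,2S,4aS,6R,8aR)-6-bromo-1-[(3E)-5-hydroxy-3-methylpent-3-en-1-yl]-2,5,5,8a-tetramethyldecahydronaphthalen-2-ol (target)
Conditions: i-Bu2AlH (4 equiv), CH2Cl2, −78 °C; aq. potassium sodium tartrate
Reagents that add atoms: none
Why: 1,2-Reduction of an α,β-unsaturated ester to the allylic alcohol with a dialkylaluminium hydride at low temperature, which should leave the alkene geometry, the secondary bromide and the tertiary alcohol untouched.

**Compound list** (bicyclic names use labdane locants unless a decalin name with CIP descriptors is given)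
1 | 4-methoxy-2,6-dimethylphenol | COc1cc(C)c(O)c(C)c1 | starting material
2 | 4,4-dimethoxy-2,6-dimethylcyclohexa-2,5-dien-1-one | CC1=CC(OC)(OC)C=C(C)C1=O | intermediate
3 | pent-1-en-3-one (ethyl vinyl ketone) | CCC(=O)C=C | starting material
4 | (Z)-tert-butyldimethyl(penta-1,3-dien-3-yloxy)silane | C=C/C(O[Si](C)(C)C(C)(C)C)=C/C | intermediate
5 | (4aS,5R,8aR)-6-(tert-butyldimethylsilyloxy)-4,4-dimethoxy-2,5,8a-trimethyl-4a,5,8,8a-tetrahydronaphthalen-1(4H)-one (cis-fused; C9 ketone, C7=C8, C6 ketal, C2=C3 silyl enol ether, 4α-Me, 5β-H, 10β-Me) | O=C1[C@]2(C)CC=C(O[Si](C)(C)C(C)(C)C)[C@H](C)[C@@H]2C(OC)(OC)C=C1C | intermediate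
6 | cis-fused 6,6-dimethoxy-4α,8,10β-trimethyldecal-1,7-diene-3,9-dione (5β-H) | O=C1[C@]2(C)C=CC(=O)[C@H](C)[C@@H]2C(OC)(OC)C=C1C | intermediate
7 | lithium dienolate of 6 (O–C3=C4, C1=C2), formed in the flask | O=C1[C@]2(C)C=CC(O[Li])=C(C)[C@@H]2C(OC)(OC)C=C1C | intermediate
8 | cis-fused 6,6-dimethoxy-4,4,8,10β-tetramethyldecal-1,7-diene-3,9-dione (5β-H) | O=C1[C@]2(C)C=CC(=O)C(C)(C)[C@@H]2C(OC)(OC)C=C1C | intermediate
9 | cis-fused 4,4,8,10β-tetramethyldecal-1,7-diene-3,6,9-trione (5β-H), formed in the flask | O=C1[C@]2(C)C=CC(=O)C(C)(C)[C@@H]2C(=O)C=C1C | intermediate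
10 | trans-fused 4,4,8,10β-tetramethyldecal-1,7-diene-3,6,9-trione (5α-H) | O=C1[C@]2(C)C=CC(=O)C(C)(C)[C@H]2C(=O)C=C1C | intermediate
11 | 7α,8α-epoxide of 10 (8β-Me) | O=C1[C@]2(C)C=CC(=O)C(C)(C)[C@H]2C(=O)[C@@H]3O[C@@]31C | intermediate
12 | C6 hydrazone of 11, formed in the flask | O=C1[C@]2(C)C=CC(=O)C(C)(C)[C@H]2C(=NN)[C@@H]3O[C@@]31C | intermediate
13 | trans-fused 8α-hydroxy-4,4,8β,10β-tetramethyldecal-1,6-diene-3,9-dione | O=C1[C@]2(C)C=CC(=O)C(C)(C)[C@H]2C=C[C@]1(C)O | intermediate
14 | trans-fused 8α-hydroxy-4,4,8β,10β-tetramethyldecalin-3,9-dione | O=C1[C@]2(C)CCC(=O)C(C)(C)[C@H]2CC[C@]1(C)O | intermediate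
15 | 3α,8α-dihydroxy-4,4,8β,10β-tetramethyl-trans-decalin-9-one | O=C1[C@]2(C)CC[C@H](O)C(C)(C)[C@H]2CC[C@]1(C)O | intermediate
16 | 3β-bromo-8α-hydroxy-4,4,8β,10β-tetramethyl-trans-decalin-9-one | O=C1[C@]2(C)CC[C@@H](Br)C(C)(C)[C@H]2CC[C@]1(C)O | intermediate
17 | 3β-bromo-4,4,8β,10β-tetramethyl-9α-[(trimethylsilyl)methyl]-trans-decalin-8α,9β-diol, formed in the flask | C[Si](C)(C)C[C@]1(O)[C@]2(C)CC[C@@H](Br)C(C)(C)[C@H]2CC[C@]1(C)O | intermediate
18 | 3β-bromo-4,4,8β,10β-tetramethyl-9-methylene-trans-decalin-8α-ol | C=C1[C@]2(C)CC[C@@H](Br)C(C)(C)[C@H]2CC[C@]1(C)O | intermediate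
19 | 9-{[3β-bromo-8α-hydroxy-4,4,8β,10β-tetramethyl-trans-decalin-9β-yl]methyl}-9-borabicyclo[3.3.1]nonane (9α-H), formed in the flask | C(B1C2CCCC1CCC2)[C@H]3[C@]4(C)CC[C@@H](Br)C(C)(C)[C@H]4CC[C@]3(C)O | intermediate
20 | 4-[(1S,2S,4aS,6R,8aR)-6-bromo-2-hydroxy-2,5,5,8a-tetramethyldecahydronaphthalen-1-yl]butan-2-one | CC(=O)CC[C@H]1[C@]2(C)CC[C@@H](Br)C(C)(C)[C@H]2CC[C@]1(C)O | intermediate
21 | ethyl (2E)-5-[(1S,2S,4aS,6R,8aR)-6-bromo-2-hydroxy-2,5,5,8a-tetramethyldecahydronaphthalen-1-yl]-3-methylpent-2-enoate | CCOC(=O)/C=C(\C)CC[C@H]1[C@]2(C)CC[C@@H](Br)C(C)(C)[C@H]2CC[C@]1(C)O | intermediate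
22 | (1S,2S,4aS,6R,8aR)-6-bromo-1-[(3E)-5-hydroxy-3-methylpent-3-en-1-yl]-2,5,5,8a-tetramethyldecahydronaphthalen-2-ol | C/C(=C\CO)CC[C@H]1[C@]2(C)CC[C@@H](Br)C(C)(C)[C@H]2CC[C@]1(C)O | target

**Totals.** 15 steps in all; longest linear sequence 14 steps (1 → 22; step 2 is the only side branch).

**Steps most likely to fail**

Step 3. The catalyst has to bind a carbonyl flanked by two methyl-bearing carbons, and bond formation creates a quaternary carbon next to the ketal. The diene may therefore be consumed by desilylation or open-chain conjugate addition before ring closure, and the choice between the enantiotopic alkene faces may be poorly controlled. The fallback keeps the same two bonds but moves stereocontrol from the catalyst to an auxiliary. It sets out from 2: ketal exchange with (R,R)-hydrobenzoin (BF3·OEt2 cat., DME, 23 °C) gives the C2-symmetric (4R,5R)-4,5-diphenyl-1,3-dioxolane monoketal F1, in which the two alkenes are homotopic and only their faces differ. Cycloaddition with 4 promoted by Me2AlCl (CH2Cl2, −78 → −40 °C) should take place on the alkene face remote from the neighbouring phenyl group and give the cis-fused silyl enol ether adduct F2 with the same C10 configuration as 5. Saegusa–Ito oxidation (Pd(OAc)2, MeCN) then gives the ring-A enone F3, LiN(i-Pr)2 gives the lithium dienolate F4, and MeI gives the 4,4-dimethyl enone ketal F5. Hydrolysis with aqueous HCl in THF releases the diol and gives 9, which equilibrates as in step 6, so the route is rejoined at 10.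

Step 11. The oxyphosphonium leaving group sits on a neopentyl carbon with an antiperiplanar axial hydrogen at C2, so elimination to the C2=C3 alkene or ionisation with methyl migration from C4 may outrun substitution. The fallback separates activation from displacement. It sets out from 15: chloromethanesulfonyl chloride and pyridine (CH2Cl2, 0 °C) should sulfonylate only the secondary alcohol and give the 3α-chloromethanesulfonate F6, an isolable ester with a better leaving group. F6 is then displaced with inversion by LiBr in DMF at 60 °C, which returns to the route at 16.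

Step 12. The C9 carbonyl lies between two fully substituted carbons and carries a neighbouring alkoxide once the hydroxyl is deprotonated, so addition of the carbanion may not occur, or base-induced α-ketol rearrangement of the alkoxide may compete. The fallback replaces addition–elimination by a non-basic titanium carbenoid: Takai–Lombardo methylenation of 16 (Zn, CH2Br2, TiCl4, THF–CH2Cl2, 0 → 23 °C) leads directly to 18, where the route is rejoined. It passes through no compound outside the list (F0).

**Further compounds**
F1 | step 3 | 2,6-dimethyl-1,4-benzoquinone 4-[(4R,5R)-4,5-diphenyl-1,3-dioxolane] monoketal | CC1=CC2(O[C@H](c3ccccc3)[C@@H](c3ccccc3)O2)C=C(C)C1=O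
F2 | step 3 | cis-fused adduct as 5 with the (4R,5R)-diphenyldioxolane ketal at C6 | O=C1[C@]2(C)CC=C(O[Si](C)(C)C(C)(C)C)[C@H](C)[C@@H]2C3(O[C@H](c4ccccc4)[C@@H](c4ccccc4)O3)C=C1C
F3 | step 3 | ring-A enone as 6 with the (4R,5R)-diphenyldioxolane ketal at C6 | O=C1[C@]2(C)C=CC(=O)[C@H](C)[C@@H]2C3(O[C@H](c4ccccc4)[C@@H](c4ccccc4)O3)C=C1C
F4 | step 3 | lithium dienolate of F3 | O=C1[C@]2(C)C=CC(O[Li])=C(C)[C@@H]2C3(O[C@H](c4ccccc4)[C@@H](c4ccccc4)O3)C=C1C
F5 | step 3 | 4,4-dimethyl enone as 8 with the (4R,5R)-diphenyldioxolane ketal at C6 | O=C1[C@]2(C)C=CC(=O)C(C)(C)[C@@H]2C3(O[C@H](c4ccccc4)[C@@H](c4ccccc4)O3)C=C1C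
F6 | step 11 | 3α-chloromethanesulfonate of 15 | O=C1[C@]2(C)CC[C@H](OS(=O)(=O)CCl)C(C)(C)[C@H]2CC[C@]1(C)O
F0 | step 12 | none | none
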